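Left-handed product cannot pass 50.0% of the charge, since left-handed substrate is no more than that share of it.

| flask | left-handed substrate | right-handed substrate | gas | free catalyst | remark |
|---|---|---|---|---|---|
| violet | 0.059 M | 0.059 M | 6 mM (held) | 0.34 mol% | run made earlier |
| green | 0.059 M | 0.059 M | 6 mM (held) | 0.75 mol% | run made earlier |
| amber | 0.088 M | 0.088 M | 6 mM (held) | 0.5 mol% | run made earlier |
| flask | 0.059 M | 0.059 M | 6.0 mM (held) | 0.5 mol% |  |

| run | time / h | left-handed product / % |
|---|---|---|
| violet | 4.00 | 10 |
| violet | 6.00 | 18 |
| violet | 8.00 | 25 |
| violet | 15.0 | 43 |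
| violet | 20.0 | 40 |
| violet | 30.0 | 51 |
| violet | 50.0 | 48 |
| green | 4.00 | 20 |
| green | 6.00 | 27 |
| green | 8.00 | 37 |
| green | 15.0 | 48 |
| green | 20.0 | 48 |
| green | 30.0 | 50 |
| green | 50.0 | 52 |
| amber | 10.0 | 34 |
| amber | 20.0 | 49 |
| amber | 30.0 | 48 |
| amber | 40.0 | 49 |
| amber | 50.0 | 49 |

(readings scatter by 2 percentage points)

- free catalyst is single-handed; left-handed substrate and right-handed substrate are mirror images of each other, charged as a racemate, each of them at the stated concentration
- at the start none of reagent is dissolved
- steps thought possible: free catalyst + left-handed substrate <-> catalyst intermediate A; free catalyst + right-handed substrate <-> catalyst intermediate B; reagent + catalyst intermediate A -> free catalyst + left-handed product; reagent + catalyst intermediate B -> free catalyst + right-handed product; gas <-> reagent; free catalyst <-> dormant form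

- apparent order in free catalyst when 30% of the left-handed substrate and right-handed substrate together are converted (percent change of the rate of making left-handed product for one percent more free catalyst charged)

Now face a puzzle. Green carries 2.21 times violet's catalyst, yet it shows 2.00 times violet's left-handed product at 4.00 h and 1.48 times at 8.00 h. Clear it by counting against the ceiling: take the logarithm of the ceiling over what is still missing, which grows with a first-order rate constant. Counted this way, green's reading at 8.00 h stands at 1.94 times violet's, against the 1.48 times of the plain readings.

Next, freeze the composition at a fixed conversion. Let the rate go as catalyst times reagent, and suppose gas supplies reagent in proportion to its gap below saturation. Balance supply against use, and the order in catalyst equals the filling, the reagent's share of saturation at that conversion. Violet and green lie either side of this flask's 0.5 mol%, so read it from them: the 6.00 h pair gives 0.700, and the 8.00 h pair gives 0.840, which shows what the scatter is worth. I commit to the first.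

The forecast says 0.5, within 0.3 to 0.75: “Sublinear catalyst dependence suggests a partial limit from reagent supply”.

The flask gives 0.68.

    free catalyst + left-handed substrate ⇌ catalyst intermediate A (K = 9.20 M⁻¹, k = 37.0 M⁻¹ s⁻¹)
    free catalyst + right-handed substrate ⇌ catalyst intermediate B (K = 130 M⁻¹, k = 2.20 M⁻¹ s⁻¹)
    reagent + catalyst intermediate A → free catalyst + left-handed product (k = 28.0 M⁻¹ s⁻¹)
    reagent + catalyst intermediate B → free catalyst + right-handed product (k = 0.290 M⁻¹ s⁻¹)
    gas ⇌ reagent, rate k5*(csat - [reagent]) (kL = 6.80 × 10⁻⁴ s⁻¹)
    free catalyst ⇌ dormant form (K = 0.860, k = 1.50 × 10⁻⁴ s⁻¹)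

Carried over, a filling of 0.700 means 4.20 mM of reagent at 30% conversion, and at 0.250 d, shortly before that conversion, the flask holds 3.99 mM. Reagent's constant with catalyst intermediate A, 28 M⁻¹ s⁻¹, stands far above its constant with catalyst intermediate B, 0.29 M⁻¹ s⁻¹, and at 0.250 d the flask's catalyst sits 75.7% as catalyst intermediate B, the resting state, against 3.26% as catalyst intermediate A.

The numbers in the tables were computed for an exercise; noise was put on by code.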